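Ring A (the epoxycyclohexane) shows, around the ring, the methyl-bearing epoxide carbon, the epoxide CH, the methine carrying the CH2 linker and the methine carrying isopropenyl. This is the pattern of a trans-5,6-disubstituted 2-methylcyclohex-2-enone. The plan cuts this enone at the bond between the two methines and at its C2=C3 double bond. In one operation an amine-catalysed Michael addition, followed by acid-driven aldol condensation and decarboxylation, joins a tert-butyl 3-oxopentanoate that already carries the acetate arm on its α-carbon to (E)-4-benzoyloxybut-2-enal. The same operation closes ring A and fixes both methines. Ring B (the bromohydrin ring) is grown afterwards on the acetate arm.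

Key step: step 4

Assumption: the sense of induction in steps 4 and 20 is taken from the accepted models (face shielding in the E-iminium ion; analogy with 4-tert-butylcyclohexanone), and since both chiral reagents are sold as either antipode, the other one is used if the sense proves opposite.

Step 1
Reactants: 1 tert-butyl 3-oxopentanoate; 2 methyl bromoacetate
Product: 3 1-tert-butyl 4-methyl 2-propanoylbutanedioate (= tert-butyl 2-(2-methoxy-2-oxoethyl)-3-oxopentanoate; racemic)
Conditions: K2CO3, acetone, reflux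
Reagents that add atoms: none
Why: SN2 C-alkylation of the stabilised β-keto ester enolate with an activated primary bromide is standard acetoacetic ester chemistry, and the new centre may be racemic because it becomes quaternary in step 4 and is re-set after decarboxylation.

Step 2
Reactants: 4 (Z)-but-2-ene-1,4-diol
Product: 5 (Z)-4-hydroxybut-2-en-1-yl benzoate
Conditions: BzCl, Et3N, CH2Cl2, 0 °C (diol in excess)
Reagents that add atoms: benzoyl chloride, O=C(Cl)c1ccccc1
Why: Statistical mono-acylation of a symmetrical diol, with the cheap diol in excess to keep diester formation low and with the Z-alkene untouched.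

Step 3
Reactants: 5 (Z)-4-hydroxybut-2-en-1-yl benzoate
Product: 6 (E)-4-oxobut-2-en-1-yl benzoate
Conditions: pyridinium chlorochromate (C5H5NH)[CrO3Cl], CH2Cl2, rt
Reagents that add atoms: none
Why: Chlorochromate oxidation of the allylic alcohol stops at the aldehyde in CH2Cl2, and the mildly acidic reagent isomerises the first-formed Z-enal to the more stable E-enal.

Step 4
Reactants: 3 1-tert-butyl 4-methyl 2-propanoylbutanedioate; 6 (E)-4-oxobut-2-en-1-yl benzoate
Product: 9 methyl 2-[(1R,6S)-6-(benzoyloxymethyl)-3-methyl-2-oxocyclohex-3-en-1-yl]acetate, via Michael adduct 7 (not isolated), via ring-closed tert-butyl keto ester 8 (not isolated)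
Conditions: (R)-2-[diphenyl(trimethylsilyloxy)methyl]pyrrolidine (20 mol %), PhCO2H (20 mol %), toluene, rt; then p-TsOH·H2O, toluene, 80 °C
Reagents that add atoms: none
Why: The secondary amine condenses with 6 to an E-configured iminium ion, one face of which is screened by the diphenyl(silyloxy)methyl group; the enol of 3 adds to the β-carbon from the open face (iminium-catalysed Michael addition of a 1,3-dicarbonyl donor, a known reaction type that also accepts fully substituted donors), and hydrolysis frees aldehyde 7. Acid then enolises the ethyl ketone towards its CH2 group, which attacks the aldehyde in a 6-(enolendo)-exo-trig aldol closure, and loss of water gives the ring double bond of 8. The same acid cleaves the tert-butyl ester to 2-methylpropene, and the resulting β-keto acid loses CO2. The benzoyloxymethyl-bearing carbon (6S) is set by the catalyst, whereas the quaternary centre of 7 needs no control, because after decarboxylation the arm-bearing carbon (1R) is an enolisable α-carbon that settles trans-diequatorial to its neighbour. The step needs regioselective aldolisation, and the substrate secures it: every other enol/carbonyl pairing would close a four-membered ring, and the methyl ester and the benzoate are inert to p-TsOH in toluene.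

Step 5
Reactants: 9 methyl 2-[(1R,6S)-6-(benzoyloxymethyl)-3-methyl-2-oxocyclohex-3-en-1-yl]acetate
Product: 11 methyl 2-[(1R,6S)-6-(benzoyloxymethyl)-3-methyl-2-(trifluoromethylsulfonyloxy)cyclohex-2-en-1-yl]acetate, via lithium enolate 10 (not isolated)
Conditions: LiBH(s-Bu)3, THF, −78 °C; then 2-[N,N-bis(trifluoromethylsulfonyl)amino]-5-chloropyridine, −78 to 0 °C
Reagents that add atoms: 2-[N,N-bis(trifluoromethylsulfonyl)amino]-5-chloropyridine, FC(F)(F)S(=O)(=O)N(c1ccc(Cl)cn1)S(=O)(=O)C(F)(F)F
Why: 1,4-Hydride addition of the bulky borohydride to a β-unsubstituted cyclohexenone gives one regiodefined enolate, and O-sulfonylation (enol triflate formation) locks the double bond between the former carbonyl carbon and the methyl-bearing carbon without ever enolising the arm-bearing stereocentre.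

Step 6
Reactants: 11 methyl 2-[(1R,6S)-6-(benzoyloxymethyl)-3-methyl-2-(trifluoromethylsulfonyloxy)cyclohex-2-en-1-yl]acetate
Product: 12 methyl 2-[(1S,6S)-6-(benzoyloxymethyl)-3-methylcyclohex-2-en-1-yl]acetate
Conditions: Pd(OAc)2, PPh3, HCO2H, n-Bu3N, DMF, 60 °C
Reagents that add atoms: none
Why: Palladium-catalysed formate reduction of a vinyl triflate (oxidative addition to zerovalent palladium, decarboxylation of the formate to a hydride, reductive elimination) replaces OTf by H with the alkene held in place, which completes the reductive transposition of the enone and leaves both esters alone.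

Step 7
Reactants: 12 methyl 2-[(1S,6S)-6-(benzoyloxymethyl)-3-methylcyclohex-2-en-1-yl]acetate
Product: 14 (3aR,4S,7R,7aR)-4-(hydroxymethyl)-7-iodo-7-methylhexahydro-1-benzofuran-2(3H)-one, via lithium hydroxy carboxylate 13 (not isolated)
Conditions: LiOH, THF/H2O, rt; then excess NaHCO3, KI, I2, 0 °C, dark
Reagents that add atoms: lithium hydroxide, [Li+].[OH-]; iodine, [I][I]
Why: Saponification of both esters is followed by iodolactonisation, in which the carboxylate can reach the ring alkene only from the face that bears its own arm and so opens the iodonium ion of the opposite face 5-exo and trans-diaxially (Fürst–Plattner) at the CH terminus, setting C–O (7aR) and C–I (7R), while the hydroxymethyl group on the other face would need a diaxial conformer to compete.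

Step 8
Reactants: 14 (3aR,4S,7R,7aR)-4-(hydroxymethyl)-7-iodo-7-methylhexahydro-1-benzofuran-2(3H)-one
Product: 15 (3aR,4S,7R,7aR)-7-iodo-7-methyl-2-oxooctahydro-1-benzofuran-4-carbaldehyde
Conditions: Dess–Martin periodinane, NaHCO3, CH2Cl2, 0 °C to rt
Reagents that add atoms: none
Why: Buffered Dess–Martin oxidation takes the primary alcohol to the aldehyde while the carboxyl group is still tied up as the lactone, so that a primary δ-hydroxy ester, which could lactonise under the basic methanolysis of step 9, is never formed.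

Step 9
Reactants: 15 (3aR,4S,7R,7aR)-7-iodo-7-methyl-2-oxooctahydro-1-benzofuran-4-carbaldehyde
Product: 16 methyl 2-[(1R,2R,3S,6S)-3-formyl-6-methyl-7-oxabicyclo[4.1.0]heptan-2-yl]acetate
Conditions: K2CO3, MeOH, 0 °C
Reagents that add atoms: methanol, CO
Why: Methanolysis of the lactone frees an axial alkoxide antiperiplanar to the axial tertiary C–I bond, and intramolecular SN2 closure (halohydrin-to-epoxide) with inversion at the methyl-bearing carbon places the epoxide oxygen on the face of the acetate arm, while the formyl-bearing carbon can only relax to the equatorial trans arrangement it already has.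

Step 10
Reactants: 16 methyl 2-[(1R,2R,3S,6S)-3-formyl-6-methyl-7-oxabicyclo[4.1.0]heptan-2-yl]acetate
Product: 17 methyl 2-[(1R,2R,3S,6S)-3-(1-hydroxyethyl)-6-methyl-7-oxabicyclo[4.1.0]heptan-2-yl]acetate (both carbinol epimers)
Conditions: MeMgBr (1.1 equiv), THF, −78 °C; pH 7 buffer at −78 °C
Reagents that add atoms: methylmagnesium bromide, C[Mg]Br
Why: Grignard addition at low temperature is selective for the aldehyde over the methyl ester and the hindered epoxide, the cold quench keeps the alkoxide from attacking the ester, and the new carbinol configuration is irrelevant because it is oxidised next.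

Step 11
Reactants: 17 methyl 2-[(1R,2R,3S,6S)-3-(1-hydroxyethyl)-6-methyl-7-oxabicyclo[4.1.0]heptan-2-yl]acetate
Product: 18 methyl 2-[(1R,2R,3S,6S)-3-acetyl-6-methyl-7-oxabicyclo[4.1.0]heptan-2-yl]acetate
Conditions: Dess–Martin periodinane, NaHCO3, CH2Cl2, rt
Reagents that add atoms: none
Why: Dess–Martin oxidation merges both carbinol epimers into one methyl ketone, the buffer protects the epoxide, and the α-stereocentre stays in its more stable equatorial orientation.

Step 12
Reactants: 18 methyl 2-[(1R,2R,3S,6S)-3-acetyl-6-methyl-7-oxabicyclo[4.1.0]heptan-2-yl]acetate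
Product: 19 methyl 2-[(1R,2R,3S,6S)-6-methyl-3-(prop-1-en-2-yl)-7-oxabicyclo[4.1.0]heptan-2-yl]acetate
Conditions: Ph3PCH3Br (slight excess over base), NaN(SiMe3)2, THF, 0 °C to rt
Reagents that add atoms: methyltriphenylphosphonium bromide, C[P+](c1ccccc1)(c1ccccc1)c1ccccc1.[Br-]
Why: Wittig methylenation converts the ketone and not the ester, and keeping the phosphonium salt in excess over the base leaves no free base that could start a Claisen-type condensation between the ketone and the ester.

Step 13
Reactants: 19 methyl 2-[(1R,2R,3S,6S)-6-methyl-3-(prop-1-en-2-yl)-7-oxabicyclo[4.1.0]heptan-2-yl]acetate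
Product: 20 N-methoxy-N-methyl-2-[(1R,2R,3S,6S)-6-methyl-3-(prop-1-en-2-yl)-7-oxabicyclo[4.1.0]heptan-2-yl]acetamide
Conditions: MeNH(OMe)·HCl, i-PrMgCl, THF, −20 °C
Reagents that add atoms: N,O-dimethylhydroxylamine hydrochloride, CNOC.Cl
Why: Aminolysis of the unhindered methyl ester by the magnesium amide of N,O-dimethylhydroxylamine (Weinreb amide formation) runs below 0 °C, where the trisubstituted epoxide and the alkene do not react.

Step 14
Reactants: 21 7-oxabicyclo[2.2.1]heptane
Product: 22 trans-4-bromocyclohexan-1-ol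
Conditions: 48% aq. HBr, rt to 50 °C
Reagents that add atoms: hydrogen bromide, Br
Why: Acid-promoted SN2 cleavage of the strained bridged ether by bromide goes with inversion to the trans-bromo alcohol, whose relative configuration has no consequence later.

Step 15
Reactants: 22 trans-4-bromocyclohexan-1-ol
Product: 23 [(trans-4-bromocyclohexyl)oxy](tert-butyl)dimethylsilane
Conditions: t-BuMe2SiCl, imidazole, DMF, rt
Reagents that add atoms: tert-butyldimethylsilyl chloride, CC(C)(C)[Si](C)(C)Cl
Why: Imidazole-promoted silylation masks the oxygen that will become the ring B ketone with a group removed by fluoride, not by the acid that a ketal would need and the epoxide would not stand.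

Step 16
Reactants: 23 [(trans-4-bromocyclohexyl)oxy](tert-butyl)dimethylsilane; 20 N-methoxy-N-methyl-2-[(1R,2R,3S,6S)-6-methyl-3-(prop-1-en-2-yl)-7-oxabicyclo[4.1.0]heptan-2-yl]acetamide
Product: 25 1-[4-(tert-butyldimethylsilyloxy)cyclohexyl]-2-[(1R,2R,3S,6S)-6-methyl-3-(prop-1-en-2-yl)-7-oxabicyclo[4.1.0]heptan-2-yl]ethan-1-one (cis/trans mixture in ring B), via cyclohexylmagnesium bromide 24 (not isolated)
Conditions: Mg, THF, 40 °C; then 20, THF, −20 to 0 °C; pH 7 buffer
Reagents that add atoms: none
Why: Weinreb ketone synthesis, in which the chelated tetrahedral adduct survives until the quench and so stops the Grignard reagent at the ketone, the hindered epoxide is not attacked in THF at this temperature, and the cis/trans mixture in ring B converges in step 19.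

Step 17
Reactants: 25 1-[4-(tert-butyldimethylsilyloxy)cyclohexyl]-2-[(1R,2R,3S,6S)-6-methyl-3-(prop-1-en-2-yl)-7-oxabicyclo[4.1.0]heptan-2-yl]ethan-1-one
Product: 26 tert-butyldimethyl[(4-{3-[(1R,2R,3S,6S)-6-methyl-3-(prop-1-en-2-yl)-7-oxabicyclo[4.1.0]heptan-2-yl]prop-1-en-2-yl}cyclohexyl)oxy]silane (cis/trans mixture in ring B)
Conditions: Ph3PCH3Br, KOt-Bu, THF, 0 to 45 °C
Reagents that add atoms: methyltriphenylphosphonium bromide, C[P+](c1ccccc1)(c1ccccc1)c1ccccc1.[Br-]
Why: Wittig methylenation with excess unstabilised ylide copes with α-branched ketones, and any enolisation towards ring B is harmless because that carbon is not yet a stereocentre of consequence.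

Step 18
Reactants: 26 tert-butyldimethyl[(4-{3-[(1R,2R,3S,6S)-6-methyl-3-(prop-1-en-2-yl)-7-oxabicyclo[4.1.0]heptan-2-yl]prop-1-en-2-yl}cyclohexyl)oxy]silane
Product: 27 4-{3-[(1R,2R,3S,6S)-6-methyl-3-(prop-1-en-2-yl)-7-oxabicyclo[4.1.0]heptan-2-yl]prop-1-en-2-yl}cyclohexan-1-ol (cis/trans mixture in ring B)
Conditions: Bu4NF, THF, rt
Reagents that add atoms: none
Why: Fluoride-induced desilylation is driven by the strong Si–F bond and is neutral to slightly basic, so the epoxide and both alkenes are untouched.

Step 19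
Reactants: 27 4-{3-[(1R,2R,3S,6S)-6-methyl-3-(prop-1-en-2-yl)-7-oxabicyclo[4.1.0]heptan-2-yl]prop-1-en-2-yl}cyclohexan-1-ol
Product: 28 4-{3-[(1R,2R,3S,6S)-6-methyl-3-(prop-1-en-2-yl)-7-oxabicyclo[4.1.0]heptan-2-yl]prop-1-en-2-yl}cyclohexan-1-one
Conditions: Dess–Martin periodinane, NaHCO3, CH2Cl2, rt
Reagents that add atoms: none
Why: Buffered Dess–Martin oxidation merges both ring B isomers into a single 4-substituted cyclohexanone whose two α-methylene groups differ only through the remote ring A.

Step 20
Reactants: 28 4-{3-[(1R,2R,3S,6S)-6-methyl-3-(prop-1-en-2-yl)-7-oxabicyclo[4.1.0]heptan-2-yl]prop-1-en-2-yl}cyclohexan-1-one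
Product: 30 trimethyl{[(4R)-4-{3-[(1R,2R,3S,6S)-6-methyl-3-(prop-1-en-2-yl)-7-oxabicyclo[4.1.0]heptan-2-yl]prop-1-en-2-yl}cyclohex-1-en-1-yl]oxy}silane, via lithium enolate 29 (not isolated)
Conditions: (S,S)-bis(1-phenylethyl)amine hydrochloride, n-BuLi (2 equiv), THF, −78 °C to rt, then −78 °C; 28; Me3SiCl; filtration through Et3N-deactivated silica
Reagents that add atoms: chlorotrimethylsilane, C[Si](C)(C)Cl
Why: Group-selective deprotonation with a C2-symmetric chiral lithium amide (as its LiCl aggregate), a known desymmetrisation of 4-substituted cyclohexanones, removes one of the two axial α-protons under reagent control, and fixing the enol double bond on that side turns the ring B methine into a stereocentre (4R), while at −78 °C the amide leaves the epoxide alone.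

Step 21
Reactants: 30 trimethyl{[(4R)-4-{3-[(1R,2R,3S,6S)-6-methyl-3-(prop-1-en-2-yl)-7-oxabicyclo[4.1.0]heptan-2-yl]prop-1-en-2-yl}cyclohex-1-en-1-yl]oxy}silane
Product: 32 (2R,4R)-2-bromo-4-{3-[(1R,2R,3S,6S)-6-methyl-3-(prop-1-en-2-yl)-7-oxabicyclo[4.1.0]heptan-2-yl]prop-1-en-2-yl}cyclohexan-1-one (bromine equatorial), via axial bromo ketone 31 (not isolated)
Conditions: N-bromosuccinimide (1.0 equiv), THF, −78 °C; then Bu4NBr, MeCN, rt; chromatography, axial epimer re-equilibrated
Reagents that add atoms: N-bromosuccinimide, O=C1CCC(=O)N1Br; tetrabutylammonium bromide (degenerate bromide exchange), CCCC[N+](CCCC)(CCCC)CCCC.[Br-]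
Why: Electrophilic α-bromination of a silyl enol ether, which is far more nucleophilic than the two 1,1-disubstituted alkenes, puts bromine on the carbon chosen in step 20 and by stereoelectronically preferred axial attack should first give 31; SN2 exchange with bromide ion then inverts this centre reversibly, the larger dipole of the equatorial bromo ketone is better solvated in MeCN so that 32 (2R, cis to the side chain) should be enriched, and the separated axial epimer goes back into the equilibration.

Step 22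
Reactants: 32 (2R,4R)-2-bromo-4-{3-[(1R,2R,3S,6S)-6-methyl-3-(prop-1-en-2-yl)-7-oxabicyclo[4.1.0]heptan-2-yl]prop-1-en-2-yl}cyclohexan-1-one
Product: 33 (1S,2R,4R)-2-bromo-1-methyl-4-{3-[(1R,2R,3S,6S)-6-methyl-3-(prop-1-en-2-yl)-7-oxabicyclo[4.1.0]heptan-2-yl]prop-1-en-2-yl}cyclohexan-1-ol (target)
Conditions: MeMgBr, Et2O, −78 °C; aq. NH4Cl at −78 °C
Reagents that add atoms: methylmagnesium bromide, C[Mg]Br
Why: Grignard addition to 2-halocyclohexanones is known to give the cis-halohydrin; with the ring locked by the equatorial side chain and bromine, the reagent takes the equatorial trajectory that avoids the axial hydrogens at C3 and C5, so methyl ends equatorial and OH axial and cis to bromine (1S), and the cold quench keeps the bromo alkoxide from rearranging.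

Compound list
1 | tert-butyl 3-oxopentanoate | CCC(=O)CC(=O)OC(C)(C)C | starting material
2 | methyl bromoacetate | COC(=O)CBr | starting material
3 | 1-tert-butyl 4-methyl 2-propanoylbutanedioate (tert-butyl 2-(2-methoxy-2-oxoethyl)-3-oxopentanoate, racemic) | CCC(=O)C(CC(=O)OC)C(=O)OC(C)(C)C | intermediate
4 | (Z)-but-2-ene-1,4-diol | OC/C=C\CO | starting material
5 | (Z)-4-hydroxybut-2-en-1-yl benzoate | OC/C=C\COC(=O)c1ccccc1 | intermediate
6 | (E)-4-oxobut-2-en-1-yl benzoate | O=C/C=C/COC(=O)c1ccccc1 | intermediate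
7 | 1-tert-butyl 4-methyl 2-[(2S)-1-(benzoyloxy)-4-oxobutan-2-yl]-2-propanoylbutanedioate (both configurations at the quaternary carbon) | CCC(=O)C(CC(=O)OC)(C(=O)OC(C)(C)C)[C@@H](COC(=O)c1ccccc1)CC=O | intermediate
8 | methyl 2-[(6S)-6-(benzoyloxymethyl)-1-(tert-butoxycarbonyl)-3-methyl-2-oxocyclohex-3-en-1-yl]acetate (both configurations at C1) | COC(=O)CC1(C(=O)OC(C)(C)C)[C@@H](COC(=O)c2ccccc2)CC=C(C)C1=O | intermediate
9 | methyl 2-[(1R,6S)-6-(benzoyloxymethyl)-3-methyl-2-oxocyclohex-3-en-1-yl]acetate | COC(=O)C[C@@H]1[C@@H](COC(=O)c2ccccc2)CC=C(C)C1=O | intermediate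
10 | lithium (5S,6R)-5-(benzoyloxymethyl)-6-(2-methoxy-2-oxoethyl)-2-methylcyclohex-1-en-1-olate | COC(=O)C[C@@H]1[C@@H](COC(=O)c2ccccc2)CCC(C)=C1O[Li] | intermediate
11 | methyl 2-[(1R,6S)-6-(benzoyloxymethyl)-3-methyl-2-(trifluoromethylsulfonyloxy)cyclohex-2-en-1-yl]acetate | COC(=O)C[C@@H]1[C@@H](COC(=O)c2ccccc2)CCC(C)=C1OS(=O)(=O)C(F)(F)F | intermediate
12 | methyl 2-[(1S,6S)-6-(benzoyloxymethyl)-3-methylcyclohex-2-en-1-yl]acetate | COC(=O)C[C@@H]1[C@@H](COC(=O)c2ccccc2)CCC(C)=C1 | intermediate
13 | lithium 2-[(1S,6S)-6-(hydroxymethyl)-3-methylcyclohex-2-en-1-yl]acetate | [Li+].[O-]C(=O)C[C@@H]1[C@@H](CO)CCC(C)=C1 | intermediate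
14 | (3aR,4S,7R,7aR)-4-(hydroxymethyl)-7-iodo-7-methylhexahydro-1-benzofuran-2(3H)-one | O=C1C[C@@H]2[C@@H](CO)CC[C@@](C)(I)[C@@H]2O1 | intermediate
15 | (3aR,4S,7R,7aR)-7-iodo-7-methyl-2-oxooctahydro-1-benzofuran-4-carbaldehyde | O=C1C[C@@H]2[C@@H](C=O)CC[C@@](C)(I)[C@@H]2O1 | intermediate
16 | methyl 2-[(1R,2R,3S,6S)-3-formyl-6-methyl-7-oxabicyclo[4.1.0]heptan-2-yl]acetate | COC(=O)C[C@@H]1[C@@H](C=O)CC[C@]2(C)O[C@H]12 | intermediate
17 | methyl 2-[(1R,2R,3S,6S)-3-(1-hydroxyethyl)-6-methyl-7-oxabicyclo[4.1.0]heptan-2-yl]acetate (both carbinol epimers) | COC(=O)C[C@@H]1[C@@H](C(C)O)CC[C@]2(C)O[C@H]12 | intermediate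
18 | methyl 2-[(1R,2R,3S,6S)-3-acetyl-6-methyl-7-oxabicyclo[4.1.0]heptan-2-yl]acetate | COC(=O)C[C@@H]1[C@@H](C(C)=O)CC[C@]2(C)O[C@H]12 | intermediate
19 | methyl 2-[(1R,2R,3S,6S)-6-methyl-3-(prop-1-en-2-yl)-7-oxabicyclo[4.1.0]heptan-2-yl]acetate | COC(=O)C[C@@H]1[C@@H](C(C)=C)CC[C@]2(C)O[C@H]12 | intermediate
20 | N-methoxy-N-methyl-2-[(1R,2R,3S,6S)-6-methyl-3-(prop-1-en-2-yl)-7-oxabicyclo[4.1.0]heptan-2-yl]acetamide | CON(C)C(=O)C[C@@H]1[C@@H](C(C)=C)CC[C@]2(C)O[C@H]12 | intermediate
21 | 7-oxabicyclo[2.2.1]heptane | C1CC2CCC1O2 | starting material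
22 | trans-4-bromocyclohexan-1-ol | O[C@H]1CC[C@H](Br)CC1 | intermediate
23 | [(trans-4-bromocyclohexyl)oxy](tert-butyl)dimethylsilane | CC(C)(C)[Si](C)(C)O[C@H]1CC[C@H](Br)CC1 | intermediate
24 | [4-(tert-butyldimethylsilyloxy)cyclohexyl]magnesium bromide (configurationally labile) | CC(C)(C)[Si](C)(C)OC1CCC([Mg]Br)CC1 | intermediate
25 | 1-[4-(tert-butyldimethylsilyloxy)cyclohexyl]-2-[(1R,2R,3S,6S)-6-methyl-3-(prop-1-en-2-yl)-7-oxabicyclo[4.1.0]heptan-2-yl]ethan-1-one (cis/trans in ring B) | CC(C)(C)[Si](C)(C)OC1CCC(CC1)C(=O)C[C@@H]1[C@@H](C(C)=C)CC[C@]2(C)O[C@H]12 | intermediate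
26 | tert-butyldimethyl[(4-{3-[(1R,2R,3S,6S)-6-methyl-3-(prop-1-en-2-yl)-7-oxabicyclo[4.1.0]heptan-2-yl]prop-1-en-2-yl}cyclohexyl)oxy]silane (cis/trans in ring B) | CC(C)(C)[Si](C)(C)OC1CCC(CC1)C(=C)C[C@@H]1[C@@H](C(C)=C)CC[C@]2(C)O[C@H]12 | intermediate
27 | 4-{3-[(1R,2R,3S,6S)-6-methyl-3-(prop-1-en-2-yl)-7-oxabicyclo[4.1.0]heptan-2-yl]prop-1-en-2-yl}cyclohexan-1-ol (cis/trans in ring B) | OC1CCC(CC1)C(=C)C[C@@H]1[C@@H](C(C)=C)CC[C@]2(C)O[C@H]12 | intermediate
28 | 4-{3-[(1R,2R,3S,6S)-6-methyl-3-(prop-1-en-2-yl)-7-oxabicyclo[4.1.0]heptan-2-yl]prop-1-en-2-yl}cyclohexan-1-one | O=C1CCC(CC1)C(=C)C[C@@H]1[C@@H](C(C)=C)CC[C@]2(C)O[C@H]12 | intermediate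
29 | lithium (4R)-4-{3-[(1R,2R,3S,6S)-6-methyl-3-(prop-1-en-2-yl)-7-oxabicyclo[4.1.0]heptan-2-yl]prop-1-en-2-yl}cyclohex-1-en-1-olate | C=C(C[C@@H]1[C@@H](C(=C)C)CC[C@]2(C)O[C@H]12)[C@@H]1CCC(O[Li])=CC1 | intermediate
30 | trimethyl{[(4R)-4-{3-[(1R,2R,3S,6S)-6-methyl-3-(prop-1-en-2-yl)-7-oxabicyclo[4.1.0]heptan-2-yl]prop-1-en-2-yl}cyclohex-1-en-1-yl]oxy}silane | C=C(C[C@@H]1[C@@H](C(=C)C)CC[C@]2(C)O[C@H]12)[C@@H]1CCC(O[Si](C)(C)C)=CC1 | intermediate
31 | (2S,4R)-2-bromo-4-{3-[(1R,2R,3S,6S)-6-methyl-3-(prop-1-en-2-yl)-7-oxabicyclo[4.1.0]heptan-2-yl]prop-1-en-2-yl}cyclohexan-1-one (bromine axial, trans to the side chain) | C=C(C[C@@H]1[C@@H](C(=C)C)CC[C@]2(C)O[C@H]12)[C@@H]1CCC(=O)[C@@H](Br)C1 | intermediate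
32 | (2R,4R)-2-bromo-4-{3-[(1R,2R,3S,6S)-6-methyl-3-(prop-1-en-2-yl)-7-oxabicyclo[4.1.0]heptan-2-yl]prop-1-en-2-yl}cyclohexan-1-one (bromine equatorial, cis to the side chain) | C=C(C[C@@H]1[C@@H](C(=C)C)CC[C@]2(C)O[C@H]12)[C@@H]1CCC(=O)[C@H](Br)C1 | intermediate
33 | (1S,2R,4R)-2-bromo-1-methyl-4-{3-[(1R,2R,3S,6S)-6-methyl-3-(prop-1-en-2-yl)-7-oxabicyclo[4.1.0]heptan-2-yl]prop-1-en-2-yl}cyclohexan-1-ol | C=C(C[C@@H]1[C@@H](C(=C)C)CC[C@]2(C)O[C@H]12)[C@@H]1CC[C@](C)(O)[C@H](Br)C1 | target

Total step count: 22.
Longest linear sequence: 19 steps (from 4 through steps 2–13 and 16–22).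

Steps most likely to fail

Step 4. Addition of the fully substituted donor may be slow and reversible. Conversion may then stall, the enal may be lost through its dienamine, or facial selectivity may erode by retro-Michael equilibration. The fallback forms the arm bond after the ring instead of before it. Setting out from 1 and 6, the same amine/acid sequence is run with the unalkylated, much less hindered keto ester. It should pass through tert-butyl 2-[(2S)-1-(benzoyloxy)-4-oxobutan-2-yl]-3-oxopentanoate F1 and give [(1S)-4-methyl-5-oxocyclohex-3-en-1-yl]methyl benzoate F2. Kinetic deprotonation of the saturated α-methylene group with LiN(i-Pr)2 in THF at −78 °C follows. Alkylation with 2, anti to the neighbouring benzoyloxymethyl group as in carvone-type enolate alkylations, comes back to the route at 9.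

Step 21. The equilibrium between the two bromo ketones may not lean far enough to the equatorial side, or the epimers may not separate, so that the C–Br centre is carried on as a mixture. The fallback replaces thermodynamic by kinetic control. Setting out from the mixture of 31 and 32, deprotonation of the acidic CHBr position with LiN(SiMe3)2 in the presence of Me3SiCl (THF, −78 °C) should give {[(4R)-2-bromo-4-{3-[(1R,2R,3S,6S)-6-methyl-3-(prop-1-en-2-yl)-7-oxabicyclo[4.1.0]heptan-2-yl]prop-1-en-2-yl}cyclohex-1-en-1-yl]oxy}trimethylsilane F3. Protodesilylation with Bu4NF/AcOH at −78 °C then delivers the proton along the axial trajectory, which pushes bromine into the equatorial position and comes back at 32.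

Step 20. The chiral amide may distinguish the two α-methylene groups poorly, because ring A is too remote to help. Ring B epimers that are hard to separate would then be carried forward. The fallback fixes the side of the enolate through an isolable enone. Setting out from 28, a desymmetrising dehydrogenation by enamine catalysis (chiral primary amine salt, 2-iodoxybenzoic acid) should give (4R)-4-{3-[(1R,2R,3S,6S)-6-methyl-3-(prop-1-en-2-yl)-7-oxabicyclo[4.1.0]heptan-2-yl]prop-1-en-2-yl}cyclohex-2-en-1-one F4, which can be purified. Conjugate reduction with LiBH(s-Bu)3 at −78 °C then gives enolate 29 regiospecifically, and Me3SiCl comes back at 30.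

Further compounds
F1 | step 4 | tert-butyl 2-[(2S)-1-(benzoyloxy)-4-oxobutan-2-yl]-3-oxopentanoate | CCC(=O)C(C(=O)OC(C)(C)C)[C@@H](COC(=O)c1ccccc1)CC=O
F2 | step 4 | [(1S)-4-methyl-5-oxocyclohex-3-en-1-yl]methyl benzoate | CC1=CC[C@H](COC(=O)c2ccccc2)CC1=O
F3 | step 21 | {[(4R)-2-bromo-4-{3-[(1R,2R,3S,6S)-6-methyl-3-(prop-1-en-2-yl)-7-oxabicyclo[4.1.0]heptan-2-yl]prop-1-en-2-yl}cyclohex-1-en-1-yl]oxy}trimethylsilane | C=C(C[C@@H]1[C@@H](C(=C)C)CC[C@]2(C)O[C@H]12)[C@@H]1CCC(O[Si](C)(C)C)=C(Br)C1
F4 | step 20 | (4R)-4-{3-[(1R,2R,3S,6S)-6-methyl-3-(prop-1-en-2-yl)-7-oxabicyclo[4.1.0]heptan-2-yl]prop-1-en-2-yl}cyclohex-2-en-1-one | C=C(C[C@@H]1[C@@H](C(=C)C)CC[C@]2(C)O[C@H]12)[C@@H]1CCC(=O)C=C1
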